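**Retrosynthetic overview**
- Target ⇒ seco hydroxy ester: the γ-lactone is closed last by O8→C12 acyl substitution, after the C6 hydroxyl has been angeloylated.
- Ten-membered ring ⇒ acyclic C6 lactol carrying a (Z)-2-(bromomethyl)enoate: the C6–C7 bond (the bond made when a farnesyl chain closes to a germacrene) is formed by an intramolecular indium Barbier allylation that sets C6 and C7 from C8.
- Allyl bromide ⇒ C7 aldehyde (Morita–Baylis–Hillman, then SN2′ bromination); C1=C10 ⇒ E-selective Horner–Wadsworth–Emmons reaction of a phosphonolactone (C8 from a glycidyl ether) with a C1 aldehyde.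
- C1–C6/C15 aldehyde ⇒ furan-2(5H)-one: asymmetric vinyl 1,4-addition (C4), lactol methyl acetal, hydroformylation.
- Ring order: carbocycle first (step 12), lactone second (step 15).

Assumption: germacrane numbering is used (lactone O on C8, angelate on C6, C14 on C10, C15 on C4); the target is 4R,6R,7R,8R with a ring-cis (CIP E) C1=C10 bond.
Abbreviations: TBS = tert-butyldimethylsilyl, PMB = 4-methoxybenzyl.

**Step 1**
Reactants: 1 furan-2(5H)-one; 2 potassium vinyltrifluoroborate
Product: 3 (4S)-4-ethenyloxolan-2-one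
Conditions: [Rh(cod)2]PF6 (3 mol %), (S)-BINAP (3.3 mol %), toluene/H2O 20:1, 100 °C
Reagents that add atoms: none
Why: Hayashi–Miyaura-type asymmetric 1,4-addition of the vinylboron reagent to the butenolide, in which the [Rh(cod)2]PF6/(S)-BINAP catalyst is expected to select the enone face as it does for cyclic enones and so sets C4 (S in this lactone, the 4R centre of the target).

**Step 2**
Reactants: 3 (4S)-4-ethenyloxolan-2-one
Product: 5 (4S)-4-ethenyl-2-methoxyoxolane (anomer mixture), via lactol 4 (not isolated)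
Conditions: i-Bu2AlH (1.1 equiv), CH2Cl2, −78 °C; then MeOH, TsOH·H2O (to pH 2), −78 °C to rt
Reagents that add atoms: methanol, SMILES: CO
Why: Partial reduction of the γ-lactone by i-Bu2AlH stops at the lactol because the tetrahedral aluminate is stable at −78 °C, and Fischer-type acetalisation in acidic methanol then masks the C6 aldehyde and O15 together as a methyl furanoside without touching C4.

**Step 3**
Reactants: 5 (4S)-4-ethenyl-2-methoxyoxolane
Product: 6 3-[(3R)-5-methoxyoxolan-3-yl]propanal (anomer mixture)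
Conditions: Rh(acac)(CO)2 (1 mol %), Xantphos (2 mol %), CO/H2 1:1 (10 bar), toluene, 70 °C
Reagents that add atoms: carbon monoxide, SMILES: [C-]#[O+]
Why: Linear-selective hydroformylation with the wide-bite-angle Rh(acac)(CO)2/Xantphos catalyst adds C1 as an aldehyde at the terminal carbon of the vinyl group and tolerates the acetal, with no new stereocentre.

**Step 4**
Reactants: 7 (2R)-2-{[(4-methoxyphenyl)methoxy]methyl}oxirane; 8 triethyl phosphonoacetate
Product: 9 diethyl [(5R)-5-{[(4-methoxyphenyl)methoxy]methyl}-2-oxooxolan-3-yl]phosphonate (C3 epimers)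
Conditions: NaH, toluene, 0 °C; then 7, 100 °C; aq HCl work-up
Reagents that add atoms: none
Why: Epoxide alkylation–lactonisation, in which the sodium enolate of the phosphonoacetate opens the epoxide at its unhindered CH2 (SN2) and the alkoxide closes onto the ethyl ester, so the C8–O bond and the configuration of 7 are carried over unchanged.

**Step 5**
Reactants: 9 diethyl [(5R)-5-{[(4-methoxyphenyl)methoxy]methyl}-2-oxooxolan-3-yl]phosphonate; 6 3-[(3R)-5-methoxyoxolan-3-yl]propanal
Product: 10 (3E,5R)-5-{[(4-methoxyphenyl)methoxy]methyl}-3-{3-[(3R)-5-methoxyoxolan-3-yl]propylidene}oxolan-2-one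
Conditions: LiCl, DBU, MeCN, 0 °C to rt
Reagents that add atoms: none
Why: Horner–Wadsworth–Emmons olefination under Masamune–Roush conditions, where reversible addition of the stabilised phosphonate favours the E alkylidene lactone (C2 trans to the carbonyl and cis to C9), which is the ring-cis C1=C10 geometry of the target, the minor Z isomer being removed by chromatography.

**Step 6**
Reactants: 10 (3E,5R)-alkylidene lactone
Product: 11 (2R,4E)-4-(hydroxymethyl)-1-[(4-methoxyphenyl)methoxy]-7-[(3R)-5-methoxyoxolan-3-yl]hept-4-en-2-ol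
Conditions: i-Bu2AlH (4 equiv), CH2Cl2, −78 to 0 °C; aq potassium sodium tartrate work-up
Reagents that add atoms: none
Why: Exhaustive 1,2-reduction of the α-alkylidene lactone with i-Bu2AlH (lactone to allylic 1,4-diol) leaves the acetal, the PMB ether and the alkene geometry untouched and creates no stereocentre.

**Step 7**
Reactants: 11 (2R,4E)-diol
Product: 12 (2R,4E)-2-(TBSO)-4-(TBSOCH2)-1-[(4-methoxyphenyl)methoxy]-7-[(3R)-5-methoxyoxolan-3-yl]hept-4-ene
Conditions: TBSCl (2.5 equiv), imidazole, DMF, rt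
Reagents that add atoms: tert-butyldimethylsilyl chloride, SMILES: CC(C)(C)[Si](C)(C)Cl
Why: Standard silyl ether formation on the primary allylic and the secondary hydroxyl, which blocks O14 and O8 with a bulky, non-chelating group that is needed later for facial control.

**Step 8**
Reactants: 12 bis-TBS PMB ether
Product: 13 (2R,4E)-2-(TBSO)-4-(TBSOCH2)-7-[(3R)-5-methoxyoxolan-3-yl]hept-4-en-1-ol
Conditions: DDQ, CH2Cl2/pH 7 phosphate buffer 10:1, 0 °C
Reagents that add atoms: none
Why: Oxidative PMB cleavage by DDQ through the benzylic oxocarbenium ion frees only the C7 hydroxyl, since silyl ethers, the acetal and the alkene are inert to buffered DDQ.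

**Step 9**
Reactants: 13 (2R,4E)-primary alcohol
Product: 14 (2R,4E)-2-(TBSO)-4-(TBSOCH2)-7-[(3R)-5-methoxyoxolan-3-yl]hept-4-enal
Conditions: Dess–Martin periodinane, CH2Cl2, 0 °C to rt
Reagents that add atoms: none
Why: Dess–Martin oxidation converts the primary alcohol to the aldehyde under neutral, non-enolising conditions, so the adjacent C8 silyloxy stereocentre is not epimerised.

**Step 10**
Reactants: 14 (2R,4E)-aldehyde; 15 methyl acrylate
Product: 16 methyl (4R,6E)-3-hydroxy-2-methylidene-4-(TBSO)-6-(TBSOCH2)-9-[(3R)-5-methoxyoxolan-3-yl]non-6-enoate (C3 epimers)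
Conditions: DABCO (1 equiv), 15 (10 equiv), MeOH (2 equiv), rt, 3–5 d
Reagents that add atoms: none
Why: Morita–Baylis–Hillman reaction of the activated α-silyloxy aldehyde with methyl acrylate under DABCO catalysis, in which the new C7 carbinol centre forms as a mixture but is erased in the next step.

**Step 11**
Reactants: 16 Morita–Baylis–Hillman adduct
Product: 17 methyl (2Z,4R,6E)-2-(bromomethyl)-4-(TBSO)-6-(TBSOCH2)-9-[(3R)-5-methoxyoxolan-3-yl]nona-2,6-dienoate
Conditions: NBS, Me2S, CH2Cl2, −20 to 0 °C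
Reagents that add atoms: N-bromosuccinimide, SMILES: O=C1CCC(=O)N1Br
Why: SN2′ bromination of the Morita–Baylis–Hillman alcohol by the bromosulfonium reagent from NBS and Me2S (Corey–Kim type) moves the alkene into conjugation and gives the thermodynamically favoured 2Z isomer with C8 cis to CH2Br and no new stereocentre.

**Step 12**
Reactants: 17 (2Z)-allylic bromide methyl acetal
Product: 19 methyl 2-[(1R,2R,4E,8R,10R)-10-hydroxy-8-(hydroxymethyl)-2-(TBSO)-4-(TBSOCH2)cyclodec-4-en-1-yl]prop-2-enoate, via lactol 18 (not isolated)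
Conditions: 0.1 M aq HCl/THF 1:4, 0 °C, 1 h; then diluted to 2 mM with THF/H2O 1:1, indium powder (3 equiv), rt
Reagents that add atoms: water, SMILES: O
Why: Acid unmasks the lactol and indium inserts into the allylic bromide for an intramolecular Barbier allylation (a reaction type that tolerates water, free hydroxyls and lactols) which closes the ten-membered ring at C6–C7 through a chair Zimmerman–Traxler transition state, where the Z-configured allylindium gives the 6,7-syn relationship and the aldehyde adds to the face of C7 anti to the bulky C8 silyloxy group (Felkin–Anh, H8 eclipsing the alkene to avoid A(1,3) strain), setting C6 and C7 as R.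

**Step 13**
Reactants: 19 macrocyclic diol
Product: 20 methyl 2-[(1R,2R,4E,8R,10R)-10-hydroxy-2-(TBSO)-4,8-bis(TBSOCH2)cyclodec-4-en-1-yl]prop-2-enoate
Conditions: TBSCl (1.05 equiv), imidazole, CH2Cl2, −20 to 0 °C
Reagents that add atoms: tert-butyldimethylsilyl chloride, SMILES: CC(C)(C)[Si](C)(C)Cl
Why: Chemoselective silylation, because the unhindered primary C15 hydroxyl reacts far faster with TBSCl/imidazole at low temperature than the secondary C6 hydroxyl flanked by the ring and the C7 branch.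

**Step 14**
Reactants: 20 C6 alcohol; 21 angelic acid
Product: 23 methyl 2-[(1R,2R,4E,8R,10R)-10-{[(2Z)-2-methylbut-2-enoyl]oxy}-2-(TBSO)-4,8-bis(TBSOCH2)cyclodec-4-en-1-yl]prop-2-enoate, via mixed anhydride 22 (not isolated)
Conditions: 2,4,6-Cl3C6H2COCl, Et3N, toluene, rt; then 20, 75 °C
Reagents that add atoms: none
Why: Yamaguchi-type esterification in which the preformed mixed anhydride acylates the hindered C6 hydroxyl at the angeloyl carbonyl without a nucleophilic catalyst, the condition known to keep the Z geometry of the angelate, and the C6–O bond is not broken so configuration is retained.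

**Step 15**
Reactants: 23 tris-TBS angelate
Product: 25 (3aR,4R,6R,9E,11aR)-6,10-bis(hydroxymethyl)-3-methylidene-2-oxo-2,3,3a,4,5,6,7,8,11,11a-decahydrocyclodeca[b]furan-4-yl (2Z)-2-methylbut-2-enoate (CNP0147777.1), via triol ester 24 (not isolated)
Conditions: HF·pyridine, pyridine, THF, 0 °C to rt; then TsOH·H2O (10 mol %), CH2Cl2, rt
Reagents that add atoms: none
Why: Global desilylation with HF·pyridine followed by acid-catalysed lactonisation (intramolecular transesterification) of the γ-hydroxy ester, in which only O8 can close a five-membered ring because O6 is acylated, so the trans ring fusion follows from the C7 and C8 configurations already in place.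

**Compound list**
1 | furan-2(5H)-one | O=C1OCC=C1 | starting material
2 | potassium vinyltrifluoroborate | C=C[B-](F)(F)F.[K+] | starting material
3 | (4S)-4-ethenyloxolan-2-one | C=C[C@H]1COC(=O)C1 | intermediate
4 | (4S)-4-ethenyloxolan-2-ol (lactol, anomer mixture) | C=C[C@H]1COC(O)C1 | intermediate
5 | (4S)-4-ethenyl-2-methoxyoxolane (anomer mixture) | C=C[C@H]1COC(OC)C1 | intermediate
6 | 3-[(3R)-5-methoxyoxolan-3-yl]propanal (anomer mixture) | O=CCC[C@H]1COC(OC)C1 | intermediate
7 | (2R)-2-{[(4-methoxyphenyl)methoxy]methyl}oxirane ((R)-PMB glycidyl ether) | COc1ccc(COC[C@H]2CO2)cc1 | starting material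
8 | triethyl phosphonoacetate | CCOC(=O)CP(=O)(OCC)OCC | starting material
9 | diethyl [(5R)-5-{[(4-methoxyphenyl)methoxy]methyl}-2-oxooxolan-3-yl]phosphonate (C3 epimers) | COc1ccc(COC[C@H]2CC(P(=O)(OCC)OCC)C(=O)O2)cc1 | intermediate
10 | (3E,5R)-5-{[(4-methoxyphenyl)methoxy]methyl}-3-{3-[(3R)-5-methoxyoxolan-3-yl]propylidene}oxolan-2-one | COc1ccc(COC[C@H]2C/C(=C\CC[C@H]3COC(OC)C3)C(=O)O2)cc1 | intermediate
11 | (2R,4E)-4-(hydroxymethyl)-1-[(4-methoxyphenyl)methoxy]-7-[(3R)-5-methoxyoxolan-3-yl]hept-4-en-2-ol | COc1ccc(COC[C@H](O)C/C(CO)=C\CC[C@H]2COC(OC)C2)cc1 | intermediate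
12 | (2R,4E)-2-(TBSO)-4-(TBSOCH2)-1-[(4-methoxyphenyl)methoxy]-7-[(3R)-5-methoxyoxolan-3-yl]hept-4-ene | COc1ccc(COC[C@H](O[Si](C)(C)C(C)(C)C)C/C(CO[Si](C)(C)C(C)(C)C)=C\CC[C@H]2COC(OC)C2)cc1 | intermediate
13 | (2R,4E)-2-(TBSO)-4-(TBSOCH2)-7-[(3R)-5-methoxyoxolan-3-yl]hept-4-en-1-ol | OC[C@H](O[Si](C)(C)C(C)(C)C)C/C(CO[Si](C)(C)C(C)(C)C)=C\CC[C@H]1COC(OC)C1 | intermediate
14 | (2R,4E)-2-(TBSO)-4-(TBSOCH2)-7-[(3R)-5-methoxyoxolan-3-yl]hept-4-enal | O=C[C@H](O[Si](C)(C)C(C)(C)C)C/C(CO[Si](C)(C)C(C)(C)C)=C\CC[C@H]1COC(OC)C1 | intermediate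
15 | methyl acrylate | C=CC(=O)OC | starting material
16 | methyl (4R,6E)-3-hydroxy-2-methylidene-4-(TBSO)-6-(TBSOCH2)-9-[(3R)-5-methoxyoxolan-3-yl]non-6-enoate (C3 epimers) | COC(=O)C(=C)C(O)[C@H](O[Si](C)(C)C(C)(C)C)C/C(CO[Si](C)(C)C(C)(C)C)=C\CC[C@H]1COC(OC)C1 | intermediate
17 | methyl (2Z,4R,6E)-2-(bromomethyl)-4-(TBSO)-6-(TBSOCH2)-9-[(3R)-5-methoxyoxolan-3-yl]nona-2,6-dienoate | COC(=O)/C(CBr)=C/[C@H](O[Si](C)(C)C(C)(C)C)C/C(CO[Si](C)(C)C(C)(C)C)=C\CC[C@H]1COC(OC)C1 | intermediate
18 | methyl (2Z,4R,6E)-2-(bromomethyl)-4-(TBSO)-6-(TBSOCH2)-9-[(3R)-5-hydroxyoxolan-3-yl]nona-2,6-dienoate (lactol) | COC(=O)/C(CBr)=C/[C@H](O[Si](C)(C)C(C)(C)C)C/C(CO[Si](C)(C)C(C)(C)C)=C\CC[C@H]1COC(O)C1 | intermediate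
19 | methyl 2-[(1R,2R,4E,8R,10R)-10-hydroxy-8-(hydroxymethyl)-2-(TBSO)-4-(TBSOCH2)cyclodec-4-en-1-yl]prop-2-enoate | C=C(C(=O)OC)[C@H]1[C@H](O[Si](C)(C)C(C)(C)C)C/C(CO[Si](C)(C)C(C)(C)C)=C\CC[C@@H](CO)C[C@H]1O | intermediate
20 | methyl 2-[(1R,2R,4E,8R,10R)-10-hydroxy-2-(TBSO)-4,8-bis(TBSOCH2)cyclodec-4-en-1-yl]prop-2-enoate | C=C(C(=O)OC)[C@H]1[C@H](O[Si](C)(C)C(C)(C)C)C/C(CO[Si](C)(C)C(C)(C)C)=C\CC[C@@H](CO[Si](C)(C)C(C)(C)C)C[C@H]1O | intermediate
21 | angelic acid, (2Z)-2-methylbut-2-enoic acid | C/C=C(/C)C(=O)O | starting material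
22 | (2Z)-2-methylbut-2-enoic 2,4,6-trichlorobenzoic anhydride | C/C=C(/C)C(=O)OC(=O)c1c(Cl)cc(Cl)cc1Cl | intermediate
23 | methyl 2-[(1R,2R,4E,8R,10R)-10-{[(2Z)-2-methylbut-2-enoyl]oxy}-2-(TBSO)-4,8-bis(TBSOCH2)cyclodec-4-en-1-yl]prop-2-enoate | C=C(C(=O)OC)[C@H]1[C@H](O[Si](C)(C)C(C)(C)C)C/C(CO[Si](C)(C)C(C)(C)C)=C\CC[C@@H](CO[Si](C)(C)C(C)(C)C)C[C@H]1OC(=O)/C(C)=C\C | intermediate
24 | methyl 2-[(1S,2R,4E,8R,10R)-2-hydroxy-4,8-bis(hydroxymethyl)-10-{[(2Z)-2-methylbut-2-enoyl]oxy}cyclodec-4-en-1-yl]prop-2-enoate | C=C(C(=O)OC)[C@H]1[C@H](O)C/C(CO)=C\CC[C@@H](CO)C[C@H]1OC(=O)/C(C)=C\C | intermediate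
25 | (3aR,4R,6R,9E,11aR)-6,10-bis(hydroxymethyl)-3-methylidene-2-oxo-2,3,3a,4,5,6,7,8,11,11a-decahydrocyclodeca[b]furan-4-yl (2Z)-2-methylbut-2-enoate | C=C1C(=O)O[C@@H]2C/C(CO)=C\CC[C@@H](CO)C[C@@H](OC(=O)/C(C)=C\C)[C@@H]12 | target

**Step count**
Total: 15 steps (3 to aldehyde 6, 1 to phosphonate 9, 11 after their union). Longest linear sequence: 14 steps (1 → 3 → 5 → 6 → 10 → 11 → 12 → 13 → 14 → 16 → 17 → 19 → 20 → 23 → 25).

**Steps most likely to fail, with fallbacks**

Step 12 (ring closure). The medium-ring transition state may not follow the open-chain chair preference, so the aldehyde could add anti instead of syn at C6; slow closure also competes with protonolysis of the allylindium. The fallback keeps the ring closure and changes how C6 is set, from retentive acylation to invertive esterification. Setting out from 17, the same operation then gives the C6-epimeric diol methyl 2-[(1R,2R,4E,8R,10S)-10-hydroxy-8-(hydroxymethyl)-2-(TBSO)-4-(TBSOCH2)cyclodec-4-en-1-yl]prop-2-enoate F1. TBSCl/imidazole at −20 °C silylates its primary hydroxyl to give methyl 2-[(1R,2R,4E,8R,10S)-10-hydroxy-2-(TBSO)-4,8-bis(TBSOCH2)cyclodec-4-en-1-yl]prop-2-enoate F2. A Mitsunobu reaction of F2 with 21 (PPh3, DIAD, toluene, 0 °C to rt) installs the angelate with inversion at C6; the carboxylate is the nucleophile, so there is no acyl activation and no Z to E isomerisation. The route is rejoined at 23.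

Step 14 (angeloylation). The C6 hydroxyl is hindered, the angelate can isomerise to the tiglate, and at 75 °C the free hydroxyl could lactonise onto the C12 ester. The fallback builds the Z-enoate on the substrate from an alkyne instead of transferring a preformed angeloyl group. Setting out from 20, DCC/DMAP esterification with but-2-ynoic acid at 0 °C gives methyl 2-[(1R,2R,4E,8R,10R)-10-(but-2-ynoyloxy)-2-(TBSO)-4,8-bis(TBSOCH2)cyclodec-4-en-1-yl]prop-2-enoate F3. Syn hydrostannation with Bu3SnH and catalytic Pd(PPh3)4 in THF puts tin on the α-carbon and gives methyl 2-[(1R,2R,4E,8R,10R)-10-{[(2E)-2-(tributylstannyl)but-2-enoyl]oxy}-2-(TBSO)-4,8-bis(TBSOCH2)cyclodec-4-en-1-yl]prop-2-enoate F4. Stille methylation with MeI (Pd2(dba)3, tri(2-furyl)phosphine, CuI, DMF) goes with retention and gives the angelate, so the route is rejoined at 23.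

Step 10 (Morita–Baylis–Hillman). The reaction is slow with a branched α-silyloxy aldehyde, and days of contact with DABCO can epimerise C8. The fallback replaces amine catalysis by a preformed α-metallated acrylate. Setting out from 14, the vinylalane generated from methyl propiolate with i-Bu2AlH and N-methylmorpholine N-oxide in THF at 0 °C adds to the aldehyde within hours and gives the same adduct directly. No new compound is formed (F0), and the route is rejoined at 16.

**Further compounds**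
F1 | step 12 | methyl 2-[(1R,2R,4E,8R,10S)-10-hydroxy-8-(hydroxymethyl)-2-(TBSO)-4-(TBSOCH2)cyclodec-4-en-1-yl]prop-2-enoate | C=C(C(=O)OC)[C@H]1[C@H](O[Si](C)(C)C(C)(C)C)C/C(CO[Si](C)(C)C(C)(C)C)=C\CC[C@@H](CO)C[C@@H]1O
F2 | step 12 | methyl 2-[(1R,2R,4E,8R,10S)-10-hydroxy-2-(TBSO)-4,8-bis(TBSOCH2)cyclodec-4-en-1-yl]prop-2-enoate | C=C(C(=O)OC)[C@H]1[C@H](O[Si](C)(C)C(C)(C)C)C/C(CO[Si](C)(C)C(C)(C)C)=C\CC[C@@H](CO[Si](C)(C)C(C)(C)C)C[C@@H]1O
F3 | step 14 | methyl 2-[(1R,2R,4E,8R,10R)-10-(but-2-ynoyloxy)-2-(TBSO)-4,8-bis(TBSOCH2)cyclodec-4-en-1-yl]prop-2-enoate | C=C(C(=O)OC)[C@H]1[C@H](O[Si](C)(C)C(C)(C)C)C/C(CO[Si](C)(C)C(C)(C)C)=C\CC[C@@H](CO[Si](C)(C)C(C)(C)C)C[C@H]1OC(=O)C#CC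
F4 | step 14 | methyl 2-[(1R,2R,4E,8R,10R)-10-{[(2E)-2-(tributylstannyl)but-2-enoyl]oxy}-2-(TBSO)-4,8-bis(TBSOCH2)cyclodec-4-en-1-yl]prop-2-enoate | C=C(C(=O)OC)[C@H]1[C@H](O[Si](C)(C)C(C)(C)C)C/C(CO[Si](C)(C)C(C)(C)C)=C\CC[C@@H](CO[Si](C)(C)C(C)(C)C)C[C@H]1OC(=O)/C([Sn](CCCC)(CCCC)CCCC)=C\C
F0 | step 10 | none | none
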